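Read at 40 h, this flask poses one question: how much substrate has gone by then, and which nucleophile's charge has to cover it?

| setting | zeta | delta | flask |
|---|---|---|---|
| substrate | 0.40 M | 0.27 M | 0.40 M |
| first nucleophile | 0.28 M | 0.28 M | 0.280 M |
| second nucleophile | 0.42 M | 0.42 M | 0.420 M |
| remark | the very flask that is asked about, followed so far | run made earlier |  |
| time |  |  | 40 h |

| run | time / h | other capture product / % | target / % | substrate / % |
|---|---|---|---|---|
| zeta | 2.00 | 7.8 | 0 | 91.3 |
| zeta | 5.00 | 20.0 | 0.6 | 80.3 |
| zeta | 10.0 | 35.5 | 0 | 64.2 |
| zeta | 15.0 | 47.8 | 0.1 | 50.9 |
| zeta | 20.0 | 59.3 | 0.4 | 41.0 |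
| delta | 1.33 | 6.2 | 0.4 | 93.4 |
| delta | 2.50 | 9.8 | 0.3 | 89.2 |
| delta | 5.00 | 19.5 | 1.0 | 80.0 |
| delta | 8.00 | 29.3 | 0.5 | 68.6 |
| delta | 15.0 | 48.6 | 0 | 52.4 |

(each reading ± 0.5 percentage points)



- share of other capture product in other capture product plus target at 40 min
- share of other capture product in other capture product plus target at 5.0 h
- share of other capture product in other capture product plus target at 40 h
- which of other capture product and target there is more of at 40 h

We work with the fraction of substrate left, f = exp(−kt), with k the first-order constant of the substrate. This flask, followed as the zeta run, has 41.0% left at 20.0 h, so k = 0.0446 h⁻¹.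

The first setting is the substrate charge. By hand it should leave f alone if the decay is first-order, and the delta run, charged with 0.27 M, gives 0.0431 h⁻¹ from its last reading, so we take k over unchanged. The second setting is time, and at 40 h we reckon f = 16.8%. The part not left, times the substrate charge, is the demand 0.333 M, the substrate gone by the time of reading, in moles per litre.

The nucleophile charges come last. They were the same in both runs, so comparing the runs does not tell us which nucleophile the other capture product consumes. The demand is more than the first nucleophile's 0.280 M but less than the second's 0.420 M. We assume that the second nucleophile pays, so that the other capture product can keep following the demand.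

The target readings of both runs show no rise and average 0.330%. We hold that level constant, although no reading stands as early as 40 min. Our shares are then 88.7% at 40 min, 98.3% at 5.0 h and 99.6% at 40 h.

The forecast gives 99.6%, 99.5% and 84.5%, with other capture product ahead. It assumes that “this product consumes the first nucleophile”, so at 40 h its share stands below ours.

The flask gives 92.6%, 99.0% and 99.7%, with other capture product ahead at 82.8% against 0.263% of target. At 40.0 h it keeps 99.6% of its first nucleophile and 12.4% of its second.

    substrate → intermediate (k = 0.0450 h⁻¹)
    second nucleophile + intermediate → other capture product (k = 39.0 L mol⁻¹ h⁻¹)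
    first nucleophile + intermediate ⇌ target (K = 2.60 L mol⁻¹, k = 59.0 L mol⁻¹ h⁻¹)
    second nucleophile → decomposed reagent (k = 0.00500 h⁻¹)

A neighbouring flask is charged with 0.25 M of second nucleophile and the same substrate charge, so its demand is again 0.333 M, more than that charge. At 40.0 h it holds 16.5% substrate and 0% of its second nucleophile, the limiting reagent there. Its other capture product reaches 59.7%, its intermediate 14.6% and its target 9.22%, a share of 86.6%.

The earlier runs and the new flask come from a simulation for an exercise; the scatter is artificial.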